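Two questions stand over this flask, and we begin with the first.

- part of the solid electrophile that has reacted (what has only dissolved counts as not reacted) at 2.5 min
- share of free nucleophile in free nucleophile and protonated nucleophile together, at 2.5 min

solid electrophile 5.0 mM; nucleophile 10.0 mM; time 2.5 min

    electrophile + nucleophile → acid set free + target (k1 = 94.5 L mol⁻¹ s⁻¹)
    nucleophile + acid set free ⇌ protonated nucleophile, settled at all times (K2 = 39000 L mol⁻¹)
    nucleophile ⇌ dormant form (K3 = 0.357, k3 = 0.0888 s⁻¹)
    solid electrophile ⇌ electrophile, rate k4*(cs4 - [electrophile]) while solid is left; crystals form when [electrophile] > cs4 (cs4 = 0.61 mM, k4 = 0.122 s⁻¹)
    nucleophile + target → over-reaction product (k5 = 3.13 L mol⁻¹ s⁻¹)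

We reckon in rates. At the start, with nucleophile as charged, electrophile reacts with a half-life of 0.73 s, shorter than the 5.68 s of dissolution. So at the start dissolution is the rate-limiting step, and we take the feed as the dissolution coefficient times the solubility, 0.0744 mM s⁻¹. At that rate the charge would be through in 67.2 s, less than the 150 s allowed, so we look at the cost instead.

Each electrophile that reacts uses one nucleophile and sets free one acid. With the equilibrium constant of protonation times the nucleophile at the start at 390, we count a second nucleophile for that acid. The charge holds 2.00 nucleophile per solid electrophile, which just pays.

The correction is the over-reaction. In our reckoning its rate rises with target from zero while nucleophile falls to zero, so we take its mean as the product of the full target and the full nucleophile divided by 6. Free nucleophile is first cut to a share of 0.737, since the dormant form balances with a relaxation half-life of 2.05 s. Set against the feed, this gives a tax of 0.258 nucleophile per electrophile, small against the two. The nucleophile price, nucleophile spent per electrophile reacted, is then 2.26. Taking nucleophile as the limiting reagent, we commit to 88.6% reacted.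

The forecast says 95%, above our figure, and 3%, on the ground that “Each electrophile consumed takes two nucleophile equivalents (one reacts, one is protonated)”. The simulation gives 93.7% and 2.98%.

In the flask, nucleophile charged less what stands free or dormant, per electrophile reacted, comes to 2.10, less than our price, with 0.834 mM of acid standing free, and our figure lies 5.1 percentage points low. The neighbour with 6.0 mM of nucleophile has a tax of 0.0930, a price of 2.09 and so a reckoned 57.3%. It gives 63.2%, again 5.9 points above, with 25.3% of the solid electrophile undissolved, nucleophile down to 1.09% of its charge, 0.890 mM of acid free, and a price, counted as in the flask, of 1.87.

(The constants are assumed; what happens was integrated by code.)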